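# Proposed total synthesis of mallotojaponin B through a pyranone-to-arene ring transformation

## Structural features

Mallotojaponin B (13) is an unsymmetrical bis(acylphloroglucinol): two hexasubstituted benzene rings joined by a single sp3 methylene carbon, with no stereocentre and no other ring. Ring A, numbered from its acetyl-bearing carbon C-1, carries OH at C-2 and C-6, the bridge at C-3, OMe at C-4 and CH3 at C-5. Ring B carries the same array (C-1' to C-6') with a prenyl group at C-5' in place of the methyl. In each ring only one of the three oxygens is methylated, the one para to the acetyl group and flanked by the two carbon substituents.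

The fragile elements are:
- the prenyl alkene, which adds an ortho hydroxyl under acid to give a chroman and is cyclised oxidatively to a chromene;
- the doubly benzylic bridge, which can re-ionise to an ortho-quinone methide in hot base or acid;
- the air-sensitive free polyphenol.

The real difficulty is differentiation. The two rings are almost the same nucleophile, so a bridge built from two arenes and a one-carbon unit has no built-in cross-selectivity. Each ring also needs six substituents and one specific O-methyl placed without regiochemical ambiguity.

The key step exploits the fact that ring A is an intact tetraketide. The eight carbons CH3–CO–C1–C6(O)–C5–C4(O)–C3–C2(O) carry oxygen on alternate atoms, so ring A is the Claisen-cyclised form of a 3,5,7-trioxooctanoate whose δ-lactone is a 2-pyranone. In that pyranone O-1/C-6, C-5, C-4, C-3 and C-2 map onto C-6(OH), C-5(CH3), C-4(OMe), C-3(bridge) and C-2(OH) of ring A. Pyranone C-3 is the innate nucleophilic carbon, and the pyranone is a far stronger acid than a phloroglucinol, which makes it a bridge partner clearly different from ring B.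

## Logic of the disconnections

13 to 10 (key disconnection). The bond cut is C-1–C-2 of ring A, between the acetyl-bearing carbon and the hydroxyl-bearing carbon next to the bridge. The C-6 oxygen is reconnected to C-2 as a lactone, so that ring A of 13 becomes the 4-methoxy-2-pyranone ring of 10 with a 2-oxopropyl chain on C-6. In one sentence: 13 is formed in the last step by methoxide ring opening and Claisen reclosure of the pyranone ring of 10. The reason for cutting here is that every substituent of ring A is then fixed by atom position in a heterocycle, not by selective substitution of a symmetric phloroglucinol. The gain is that 10 is an isomer of 13 needing no protecting group, and its two halves are electronically different. The demand on the forward step is Claisen (C-acylation) closure in preference to aldol closure, under conditions that leave the bridge, the prenyl group and the free ring B phenols intact. The open-chain ester 11 and the non-aromatic dione 12 lie on the way.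

10 to 9. The O–CH3 bond on the pyranone 4-oxygen is cut. It is placed late because the free 4-hydroxyl is needed to make C-3 nucleophilic for the bridge. The demand is methylation of the most acidic hydroxyl of 9 (the vinylogous acid) in the presence of two chelated phenols, and at O-4 rather than O-2.

9 to 3 and 7. The bond between the bridge carbon and pyranone C-3 is cut; this bond becomes the ring A C-3–CH2 bond of 13. Ring B arrives as an ortho-quinone methide 8 released from 3, and the pyranone 7 is the nucleophile. The gain is full convergence: a hexasubstituted arene already holding the bridge carbon, plus a small heterocycle. The demand is C-3 alkylation of 7 rather than reaction at O-4 or at the side-chain methylene. The cross-selectivity is structural: 3 has no free ring carbon and cannot couple with itself.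

3 to 2 to 1. First the ring B–CH2N bond is cut (aminomethylation at the only free ring carbon of 2), then the ring B–prenyl bond (C-alkylation of 1, whose two free ring carbons are equivalent). The demand on the prenylation is C- over O-alkylation and mono- over bis-alkylation, under base only.

7 to 6. The bond between the side-chain methylene and the ketone carbon is cut: acylation of the 6-methyl carbanion of 6. The demand is deprotonation at the 6-methyl (vinylogous to the lactone carbonyl) and not at the 5-methyl or at C-3.

6 to 5 to 4. The lactone C–O bond is cut to give the diketo ester 5, then the C-4–C-5 bond of 5 is cut to give 4 and an acetyl donor. This places the future ring A methyl on the correct carbon from the start, because it is the terminal CH3CH2 group of 4.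

## Other disconnections considered

Alternative 1: The first idea is to cut one or both aryl–CH2 bonds of the bridge between two finished arenes. The forward step would condense the ring A monomer A1 and 2 with formaldehyde, or, stepwise, add A1 to the ortho-quinone methide 8 released from 3. This is the shortest plan. In the one-pot form, however, nothing in the mechanism distinguishes two nearly identical phloroglucinol nucleophiles, so cross-coupling would be statistical. The stepwise form moves the regiochemical burden into A1, which must be made by mono-C-methylation and mono-O-methylation of a phloroglucinol that tends to over-alkylate and dearomatise. The chosen plan builds ring A with its substituents fixed by the atoms of a pyranone, at the cost of a few more steps.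

Alternative 2: An electrochemical plan would cut the same ring B–CH2 bond but start the bridge carbon as a C-methyl group. Anodic two-electron oxidation of the symmetric dimethyl monomer A2 would give the ortho-quinone methide A3, to be trapped by 2. The precursor is attractively symmetric. The weakness is that 2, a free phloroglucinol with an ortho-prenyl group, should be oxidised at a potential no higher than A2, with oxidative cyclisation to a chromene expected. The product also holds a doubly activated diarylmethane CH2 that is more oxidisable than the methyl of A2. A3 cannot be accumulated ahead of the nucleophile either, since such species dimerise by hetero-Diels–Alder reaction. The chosen key step is redox-neutral and avoids all three problems.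

Alternative 3: Both arenes could be made at once from the bis-pyranone A4 by a double ring opening and Claisen reclosure, without any aromatic starting material. A4 would come from 6 and the 5-prenyl pyranone A5 through a methylene link, followed by O-methylation and acylation of both 6-methyl groups. This fails on selectivity and step economy. Joining two almost identical 4-hydroxypyranones through formaldehyde brings back the statistical problem. A5 needs its own multi-step synthesis. The double 6-methyl acylation must be carried out beside a doubly allylic prenyl CH2. The chosen plan takes ring B from a commercial arene in two steps and uses the ring transformation only where it removes a regiochemical problem.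

Key step: step 8

Remark: 1, 4 and the reagents named on the Conditions lines are taken to be commercial. The target is achiral; the stereocentres of 5, 11 and 12 are uncontrolled and are erased by enolisation or aromatisation.

## Route

Step 1
Reactants: 1 1-(2,6-dihydroxy-4-methoxyphenyl)ethan-1-one
Product: 2 1-[2,6-dihydroxy-4-methoxy-3-(3-methylbut-2-en-1-yl)phenyl]ethan-1-one
Conditions: prenyl bromide (0.9 equiv), 10% aq. KOH, 0 °C to rt; unreacted 1 recovered
Reagents that add atoms: prenyl bromide (1-bromo-3-methylbut-2-ene), CC(C)=CCBr
Why: Base-mediated C-alkylation of an ambident phloroglucinol phenoxide, with water hydrogen-bonding the oxygens so that carbon attack is favoured; the two free ring carbons of 1 are equivalent, so only one mono-C-prenyl isomer can form, a deficit of bromide limits bis-alkylation, and the absence of acid avoids chroman formation.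

Step 2
Reactants: 2 1-[2,6-dihydroxy-4-methoxy-3-(3-methylbut-2-en-1-yl)phenyl]ethan-1-one
Product: 3 1-{3-[(dimethylamino)methyl]-2,6-dihydroxy-4-methoxy-5-(3-methylbut-2-en-1-yl)phenyl}ethan-1-one
Conditions: CH2=NMe2+ I− (1.2 equiv), CH2Cl2, 0 °C to rt; aq. NaHCO3
Reagents that add atoms: Eschenmoser's salt (N,N-dimethylmethyleneiminium iodide), C=[N+](C)C.[I-]
Why: Phenolic Mannich aminomethylation, an electrophilic aromatic substitution by a preformed iminium ion at the only free ring carbon of 2; using the preformed iminium avoids free formaldehyde and hence diarylmethane formation, and the prenyl alkene is far less nucleophilic than the phloroglucinol ring.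

Step 3
Reactants: 4 methyl 3-oxopentanoate
Product: 5 methyl 4-methyl-3,5-dioxohexanoate (racemic at C-4, largely enolised)
Conditions: LiN(iPr)2 (2.2 equiv), THF, −78 to 0 °C; MeC(O)N(OMe)Me, −78 to 0 °C; 1 M HCl
Reagents that add atoms: N-methoxy-N-methylacetamide, CC(=O)N(C)OC
Why: γ-Acylation of a β-keto ester dianion: the more basic γ-carbanion attacks the Weinreb amide, whose chelated tetrahedral adduct survives until work-up and so prevents over-addition; the C-4 stereocentre is not controlled and disappears in step 4.

Step 4
Reactants: 5 methyl 4-methyl-3,5-dioxohexanoate
Product: 6 4-hydroxy-5,6-dimethyl-2H-pyran-2-one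
Conditions: DBU (1.2 equiv), toluene, reflux; dilute HCl wash
Reagents that add atoms: none
Why: Base-promoted enol lactonisation of a 3,5-diketo ester, the standard entry to 4-hydroxy-6-alkyl-2-pyranones: the C-5 enolate oxygen attacks the ester in a six-membered closure with loss of methanol and the product is a stable vinylogous acid.

Step 5
Reactants: 6 4-hydroxy-5,6-dimethyl-2H-pyran-2-one
Product: 7 4-hydroxy-5-methyl-6-(2-oxopropyl)-2H-pyran-2-one
Conditions: LiN(iPr)2 (3 equiv), THF–DMPU, −78 to −30 °C; MeC(O)N(OMe)Me; 1 M HCl
Reagents that add atoms: N-methoxy-N-methylacetamide, CC(=O)N(C)OC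
Why: Dianion chemistry of 4-hydroxy-6-methyl-2-pyranones: the first equivalent of base gives the lithium pyronate, the next removes a proton from the 6-methyl group (vinylogous to the lactone carbonyl, whereas the 5-methyl is not conjugated to a carbonyl), and the carbanion is acylated by the Weinreb amide, the ketone being released only on work-up.

Step 6
Reactants: 3 1-{3-[(dimethylamino)methyl]-2,6-dihydroxy-4-methoxy-5-(3-methylbut-2-en-1-yl)phenyl}ethan-1-one, 7 4-hydroxy-5-methyl-6-(2-oxopropyl)-2H-pyran-2-one
Product: 9 3-{[3-acetyl-2,4-dihydroxy-6-methoxy-5-(3-methylbut-2-en-1-yl)phenyl]methyl}-4-hydroxy-5-methyl-6-(2-oxopropyl)-2H-pyran-2-one, via ortho-quinone methide 8 (not isolated)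
Conditions: 7 (1.1 equiv), 1,4-dioxane, 90 °C, slow N2 stream
Reagents that add atoms: none
Why: The acidic pyranone (pKa about 5) protonates the Mannich base, thermal β-elimination of dimethylamine gives ortho-quinone methide 8, and the soft pyronate adds through C-3 (Michael addition with rearomatisation), the known behaviour of 4-hydroxy-2-pyranones and 4-hydroxycoumarins toward ortho-quinone methides; 3 has no free ring carbon and cannot self-couple, and the side-chain methylene of 7 is far less acidic than its 4-hydroxyl.

Step 7
Reactants: 9 3-{[3-acetyl-2,4-dihydroxy-6-methoxy-5-(3-methylbut-2-en-1-yl)phenyl]methyl}-4-hydroxy-5-methyl-6-(2-oxopropyl)-2H-pyran-2-one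
Product: 10 3-{[3-acetyl-2,4-dihydroxy-6-methoxy-5-(3-methylbut-2-en-1-yl)phenyl]methyl}-4-methoxy-5-methyl-6-(2-oxopropyl)-2H-pyran-2-one
Conditions: MeOH (3 equiv), PPh3 (1.1 equiv), DIAD (1.1 equiv), THF, 0 °C to rt
Reagents that add atoms: methanol, CO
Why: Mitsunobu O-alkylation selects by acidity: the betaine deprotonates the vinylogous acid (pKa about 5) well before the phenols, which are hydrogen-bonded to the acetyl group (pKa about 8 to 9), and the pyronate attacks the methoxyphosphonium ion through O-4, the established regiochemistry for 4-hydroxy-2-pyranones; excess methanol keeps the phosphonium on the alcohol and not on the enol.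

Step 8
Reactants: 10 3-{[3-acetyl-2,4-dihydroxy-6-methoxy-5-(3-methylbut-2-en-1-yl)phenyl]methyl}-4-methoxy-5-methyl-6-(2-oxopropyl)-2H-pyran-2-one
Product: 13 mallotojaponin B (1-[3-{[3-acetyl-2,4-dihydroxy-6-methoxy-5-(3-methylbut-2-en-1-yl)phenyl]methyl}-2,6-dihydroxy-4-methoxy-5-methylphenyl]ethan-1-one), via ring-opened enoate ester 11 (not isolated), via cyclohexenedione 12 (not isolated)
Conditions: Mg(OMe)2 (8 equiv), MeOH, 60 °C, Ar; cold 1 M HCl to pH 3
Reagents that add atoms: none
Why: Methoxide adds to the lactone carbonyl C-2 of 10 and the ring opens to the magnesium-chelated enolate of ester 11, whose (2E)-enoate geometry, inherited from the ring, holds the ester carbon within reach of chain carbon C-6. The 5,7-diketone of 11 sits as a magnesium β-diketonate whose central carbon acylates the ester in a six-membered exo-trig Claisen (Dieckmann-type) closure, the metal bridging diketonate and ester carbonyl so that C-acylation is preferred; loss of methoxide gives 12, which enolises to aromatic ring A of 13, the thermodynamic sink as its magnesium chelate. The closest known reaction type is the magnesium alkoxide recyclisation of 4-methoxy-6-(2-oxoalkyl)-2-pyranones to 4-O-methyl acylphloroglucinols, the laboratory counterpart of the tetraketide Claisen cyclisation, and 10 is a more substituted member of that substrate class. The selectivity needed is Claisen over aldol closure: the aldol mode that leads to resorcylates requires chain C-2 as a carbanion, but in 11 that carbon is an enol ether alkene carbon bearing the benzylic substituent, so an adduct there could not aromatise and would revert. No stereocentre is created; the C-4 centre of 11 and both centres of 12 vanish on enolisation. Regiochemistry follows from atom mapping alone: the ring oxygen and the lactone carbonyl become the two free hydroxyls flanking the acetyl group, the 4-methoxyl becomes the single O-methyl, and the 5-methyl and the benzylic carbon end up on either side of it. The ring B phenols are held as magnesium chelates with their acetyl group, and if one displaced the 4-methoxyl by addition–elimination the large excess of methoxide should reverse it, aryloxide being the better leaving group. The net change is an isomerisation (C25H30O8), so no reagent atom remains in 13.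

## Compound list

1 | 1-(2,6-dihydroxy-4-methoxyphenyl)ethan-1-one | CC(=O)c1c(O)cc(OC)cc1O | starting material
2 | 1-[2,6-dihydroxy-4-methoxy-3-(3-methylbut-2-en-1-yl)phenyl]ethan-1-one | CC(=O)c1c(O)cc(OC)c(CC=C(C)C)c1O | intermediate
3 | 1-{3-[(dimethylamino)methyl]-2,6-dihydroxy-4-methoxy-5-(3-methylbut-2-en-1-yl)phenyl}ethan-1-one | CC(=O)c1c(O)c(CN(C)C)c(OC)c(CC=C(C)C)c1O | intermediate
4 | methyl 3-oxopentanoate | CCC(=O)CC(=O)OC | starting material
5 | methyl 4-methyl-3,5-dioxohexanoate (racemic at C-4, largely enolised) | COC(=O)CC(=O)C(C)C(C)=O | intermediate
6 | 4-hydroxy-5,6-dimethyl-2H-pyran-2-one | CC1=C(C)C(O)=CC(=O)O1 | intermediate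
7 | 4-hydroxy-5-methyl-6-(2-oxopropyl)-2H-pyran-2-one | CC(=O)CC1=C(C)C(O)=CC(=O)O1 | intermediate
8 | 2-acetyl-3-hydroxy-5-methoxy-6-methylidene-4-(3-methylbut-2-en-1-yl)cyclohexa-2,4-dien-1-one (ortho-quinone methide) | C=C1C(OC)=C(CC=C(C)C)C(O)=C(C(C)=O)C1=O | intermediate (not isolated)
9 | 3-{[3-acetyl-2,4-dihydroxy-6-methoxy-5-(3-methylbut-2-en-1-yl)phenyl]methyl}-4-hydroxy-5-methyl-6-(2-oxopropyl)-2H-pyran-2-one | CC(=O)CC1=C(C)C(O)=C(Cc2c(O)c(C(C)=O)c(O)c(CC=C(C)C)c2OC)C(=O)O1 | intermediate
10 | 3-{[3-acetyl-2,4-dihydroxy-6-methoxy-5-(3-methylbut-2-en-1-yl)phenyl]methyl}-4-methoxy-5-methyl-6-(2-oxopropyl)-2H-pyran-2-one | CC(=O)CC1=C(C)C(OC)=C(Cc2c(O)c(C(C)=O)c(O)c(CC=C(C)C)c2OC)C(=O)O1 | intermediate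
11 | methyl (2E)-2-{[3-acetyl-2,4-dihydroxy-6-methoxy-5-(3-methylbut-2-en-1-yl)phenyl]methyl}-3-methoxy-4-methyl-5,7-dioxooct-2-enoate (racemic at C-4, present as its magnesium enolate) | COC(=O)/C(Cc1c(O)c(C(C)=O)c(O)c(CC=C(C)C)c1OC)=C(/OC)C(C)C(=O)CC(C)=O | intermediate (not isolated)
12 | 6-acetyl-2-{[3-acetyl-2,4-dihydroxy-6-methoxy-5-(3-methylbut-2-en-1-yl)phenyl]methyl}-3-methoxy-4-methylcyclohex-2-ene-1,5-dione (mixture of labile stereoisomers) | CC(=O)C1C(=O)C(C)C(OC)=C(Cc2c(O)c(C(C)=O)c(O)c(CC=C(C)C)c2OC)C1=O | intermediate (not isolated)
13 | mallotojaponin B, 1-[3-{[3-acetyl-2,4-dihydroxy-6-methoxy-5-(3-methylbut-2-en-1-yl)phenyl]methyl}-2,6-dihydroxy-4-methoxy-5-methylphenyl]ethan-1-one | COc1c(C)c(O)c(C(C)=O)c(O)c1Cc1c(O)c(C(C)=O)c(O)c(CC=C(C)C)c1OC | target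

## Step count and least certain steps

Total step count: 8. Longest linear sequence: 6 steps (steps 3, 4, 5, 6, 7 and 8, from 4). The ring B branch (steps 1 and 2) joins at step 6.

**Step 8 (key step).** Three processes are most likely to interfere:
- slow or incomplete methoxide attack at a lactone carbonyl flanked by a fully substituted C-3, which would leave the sequence at the open-chain stage;
- re-ionisation of the doubly benzylic bridge in hot base, once ring A is a phloroglucinol, with exchange of the aryl partners;
- addition–elimination of a ring B phenoxide at pyranone C-4.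

The fallback reverses the order of ring transformation and bridge formation and uses only the simple pyranone. It sets out from 7 and returns at 13. Mitsunobu methylation of 7 (MeOH, PPh3, DIAD, THF) would give 4-methoxy-5-methyl-6-(2-oxopropyl)-2H-pyran-2-one F1. Treatment of F1 with Mg(OMe)2 in MeOH, now with no second ring and no bridge present, would give 1-(2,6-dihydroxy-4-methoxy-3-methylphenyl)ethan-1-one F2 (identical with A1). Heating F2 with 3 in 1,4-dioxane, through 8, should alkylate the only free ring carbon of F2 and give 13.

**Step 7.** The likely failures are methylation at the lactone oxygen O-2 (giving a 2-methoxy-4-pyranone) or at a ring B phenol, and activation of the pyranone enol followed by cyclodehydration onto the neighbouring phenol. The cause is that the hindered, 3-substituted pyronate has two oxygen termini and a nearby phenol. The fallback moves the methylation to the end; it sets out from 9 and returns at 13. Mg(OMe)2 in MeOH at reflux would convert the free 4-hydroxypyranone of 9 into the trihydroxy ring A compound 1-[3-{[3-acetyl-2,4-dihydroxy-6-methoxy-5-(3-methylbut-2-en-1-yl)phenyl]methyl}-2,4,6-trihydroxy-5-methylphenyl]ethan-1-one F3. F3 has one hydroxyl para to an acetyl group; it is the most acidic and the only one that cannot chelate a carbonyl. One equivalent of Me2SO4 with K2CO3 in acetone should methylate it selectively to 13.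

**Step 6.** The likely failures are alkylation of 7 at O-4 or at the side-chain methylene instead of C-3, sluggish loss of dimethylamine, and cyclodehydration of the adduct to a pyranochromene. The fallback exchanges the roles of the partners; it sets out from 7 and returns at 9. Eschenmoser's salt with 7 in CH2Cl2 would give 3-[(dimethylamino)methyl]-4-hydroxy-5-methyl-6-(2-oxopropyl)-2H-pyran-2-one F4. Heating F4 with 2 in 1,4-dioxane would release 5-methyl-3-methylidene-6-(2-oxopropyl)-2H-pyran-2,4(3H)-dione F5, an exocyclic enedione. Compound 2 has a single free ring carbon and should add to F5 there to give 9.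

**Step 5.** The likely failures are incomplete second deprotonation because of aggregation of the lithium pyronate, and competing acylation at C-3 or at oxygen. The fallback builds the oxopropyl chain before the lactone is closed; it sets out from 4 and returns at 7. The dianion of 4 (LiN(iPr)2, THF) would be acylated with ethyl (2-methyl-1,3-dioxolan-2-yl)acetate to give methyl 4-methyl-6-(2-methyl-1,3-dioxolan-2-yl)-3,5-dioxohexanoate F6. DBU in toluene at reflux would close F6 to 4-hydroxy-5-methyl-6-[(2-methyl-1,3-dioxolan-2-yl)methyl]-2H-pyran-2-one F7. Aqueous HCl in THF would remove the ketal to give 7.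

**Step 1.** The likely failures are O-alkylation in place of C-alkylation and a second alkylation of the product, because the phenoxide is ambident and 2 is as nucleophilic as 1. The fallback delivers the prenyl group by a sigmatropic shift from oxygen; it sets out from 1 and returns at 2. Mono-O-alkylation of 1 with 3-chloro-3-methylbut-1-yne (K2CO3, KI, CuI cat., acetone) would give 1-{2-hydroxy-4-methoxy-6-[(2-methylbut-3-yn-2-yl)oxy]phenyl}ethan-1-one F8. Semi-hydrogenation (H2, Pd on CaCO3 poisoned with Pb(OAc)2, quinoline) would give 1-{2-hydroxy-4-methoxy-6-[(2-methylbut-3-en-2-yl)oxy]phenyl}ethan-1-one F9. Aromatic Claisen rearrangement of F9 (N,N-diethylaniline, 130 °C) would move the allyl unit, with inversion, to the free ortho carbon and give 2.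

## Further compounds

F1 | step 8 | 4-methoxy-5-methyl-6-(2-oxopropyl)-2H-pyran-2-one | CC(=O)CC1=C(C)C(OC)=CC(=O)O1
F2 | step 8 | 1-(2,6-dihydroxy-4-methoxy-3-methylphenyl)ethan-1-one | CC(=O)c1c(O)cc(OC)c(C)c1O
F3 | step 7 | 1-[3-{[3-acetyl-2,4-dihydroxy-6-methoxy-5-(3-methylbut-2-en-1-yl)phenyl]methyl}-2,4,6-trihydroxy-5-methylphenyl]ethan-1-one | CC(=O)c1c(O)c(C)c(O)c(Cc2c(O)c(C(C)=O)c(O)c(CC=C(C)C)c2OC)c1O
F4 | step 6 | 3-[(dimethylamino)methyl]-4-hydroxy-5-methyl-6-(2-oxopropyl)-2H-pyran-2-one | CC(=O)CC1=C(C)C(O)=C(CN(C)C)C(=O)O1
F5 | step 6 | 5-methyl-3-methylidene-6-(2-oxopropyl)-2H-pyran-2,4(3H)-dione | CC(=O)CC1=C(C)C(=O)C(=C)C(=O)O1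
F6 | step 5 | methyl 4-methyl-6-(2-methyl-1,3-dioxolan-2-yl)-3,5-dioxohexanoate (racemic at C-4) | COC(=O)CC(=O)C(C)C(=O)CC1(C)OCCO1
F7 | step 5 | 4-hydroxy-5-methyl-6-[(2-methyl-1,3-dioxolan-2-yl)methyl]-2H-pyran-2-one | CC1(CC2=C(C)C(O)=CC(=O)O2)OCCO1
F8 | step 1 | 1-{2-hydroxy-4-methoxy-6-[(2-methylbut-3-yn-2-yl)oxy]phenyl}ethan-1-one | CC(=O)c1c(O)cc(OC)cc1OC(C)(C)C#C
F9 | step 1 | 1-{2-hydroxy-4-methoxy-6-[(2-methylbut-3-en-2-yl)oxy]phenyl}ethan-1-one | CC(=O)c1c(O)cc(OC)cc1OC(C)(C)C=C
A1 | alternative 1 | 1-(2,6-dihydroxy-4-methoxy-3-methylphenyl)ethan-1-one | CC(=O)c1c(O)cc(OC)c(C)c1O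
A2 | alternative 2 | 1-(2,6-dihydroxy-4-methoxy-3,5-dimethylphenyl)ethan-1-one | CC(=O)c1c(O)c(C)c(OC)c(C)c1O
A3 | alternative 2 | 2-acetyl-3-hydroxy-5-methoxy-4-methyl-6-methylidenecyclohexa-2,4-dien-1-one | C=C1C(OC)=C(C)C(O)=C(C(C)=O)C1=O
A4 | alternative 3 | 4-methoxy-3-{[4-methoxy-5-methyl-2-oxo-6-(2-oxopropyl)-2H-pyran-3-yl]methyl}-5-(3-methylbut-2-en-1-yl)-6-(2-oxopropyl)-2H-pyran-2-one | CC(=O)CC1=C(C)C(OC)=C(CC2=C(OC)C(CC=C(C)C)=C(CC(C)=O)OC2=O)C(=O)O1
A5 | alternative 3 | 4-hydroxy-6-methyl-5-(3-methylbut-2-en-1-yl)-2H-pyran-2-one | CC1=C(CC=C(C)C)C(O)=CC(=O)O1
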